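The seven-membered carbocycle is cut into a three-carbon unit C1–C5–C6 and a four-carbon unit C7–C8–C9–C10. Its α-face triad (C6–O, C7–C11 and C10–Me, all cis) is the signature of a boat Cope rearrangement. A rhodium vinylcarbenoid from a 4-siloxy vinyldiazoacetate cyclopropanates the (Z)-silyl enol ether of a Roche-ester-derived 2-siloxydiene; the cis-divinylcyclopropane then rearranges. This forms C1–C10 and C6–C7 in one operation and sets C6, C7 and C10. Both precursors are acyclic. The cycloheptadiene keeps an enoate (for C1 and C5) and an enol ether (for C9) as handles for the remaining oxygens.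

Key step: step 7

Remark (labels used below): ring carbons are C1 (carbinol carrying the crotonoyl carbons C2–C4), C5 (angelate carbon), C6 (lactone O–CH), C7 (lactone C–CH carrying C11, whose carbonyl carbon is C12), C8, C9 (carbinol) and C10 (CH–Me). α is the ring face of C1–OH, C6–O, C7–C11 and C10–Me; β is the face of C5–O, C9–O and the C1 acyl group.

Step 1
Reactants: 1 methyl (S)-3-hydroxy-2-methylpropanoate
Product: 2 methyl (S)-3-(tert-butyldimethylsilyloxy)-2-methylpropanoate
Conditions: TBSCl, imidazole, CH2Cl2, rt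
Reagents that add atoms: tert-butyldimethylsilyl chloride, CC(C)(C)[Si](C)(C)Cl
Why: Silyl ether formation on the primary alcohol; the future C11 stereocenter comes from the chiral pool and is not touched.

Step 2
Reactants: 2 methyl (S)-3-(tert-butyldimethylsilyloxy)-2-methylpropanoate
Product: 3 (S)-3-(tert-butyldimethylsilyloxy)-2-methylpropanal
Conditions: DIBAL, CH2Cl2, −78 °C; Rochelle salt work-up
Reagents that add atoms: none
Why: Partial DIBAL reduction of the ester through a tetrahedral aluminate that is stable at −78 °C should give the aldehyde without epimerising the α-center.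

Step 3
Reactants: 3 (S)-3-(tert-butyldimethylsilyloxy)-2-methylpropanal; 4 diethyl (2-oxobutyl)phosphonate
Product: 5 (4E,6R)-7-(tert-butyldimethylsilyloxy)-6-methylhept-4-en-3-one
Conditions: LiCl, iPr2NEt, MeCN, rt
Reagents that add atoms: none
Why: Horner–Wadsworth–Emmons olefination under Masamune–Roush conditions should give the E-enone (C7=C8), and the mild base should spare the α-stereocenter.

Step 4
Reactants: 5 (4E,6R)-7-(tert-butyldimethylsilyloxy)-6-methylhept-4-en-3-one
Product: 6 (2Z,4E,6R)-3,7-bis(tert-butyldimethylsilyloxy)-6-methylhepta-2,4-diene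
Conditions: TBSOTf, Et3N, CH2Cl2, −78 → 0 °C
Reagents that add atoms: tert-butyldimethylsilyl triflate, CC(C)(C)[Si](C)(C)OS(=O)(=O)C(F)(F)F
Why: Soft enolisation of the ethyl ketone on its α′ side (silyl enol ether formation) should give the cross-conjugated 2-siloxydiene with Z geometry, the methyl lying cis to the siloxy group to avoid allylic strain with the vinyl group.

Step 5
Reactants: 7 ethyl diazoacetate; 8 (tert-butyldimethylsilyloxy)acetaldehyde
Product: 9 ethyl 4-(tert-butyldimethylsilyloxy)-2-diazo-3-hydroxybutanoate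
Conditions: DBU (cat.), MeCN, rt
Reagents that add atoms: none
Why: Base-catalysed aldol-type addition of the diazoacetate to the aldehyde; the carbinol center is racemic and is removed in step 6.

Step 6
Reactants: 9 ethyl 4-(tert-butyldimethylsilyloxy)-2-diazo-3-hydroxybutanoate
Product: 10 ethyl (E)-4-(tert-butyldimethylsilyloxy)-2-diazobut-3-enoate
Conditions: POCl3, Et3N, CH2Cl2, 0 °C → rt
Reagents that add atoms: none
Why: Dehydration of the β-hydroxy-α-diazo ester should give the vinyldiazoacetate, the only possible elimination being toward the CH2OTBS carbon, with the E enol ether favoured.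

Step 7
Reactants: 6 (2Z,4E,6R)-3,7-bis(tert-butyldimethylsilyloxy)-6-methylhepta-2,4-diene; 10 ethyl (E)-4-(tert-butyldimethylsilyloxy)-2-diazobut-3-enoate
Product: 12 all-cis cyclohepta-1(5),8-diene ethyl ester, via cis-divinylcyclopropane 11 (not isolated)
Conditions: Rh2(R-DOSP)4 (dirhodium tetrakis[(R)-N-(4-dodecylbenzenesulfonyl)prolinate], 1 mol %), hexanes, −40 °C → rt, slow addition of 10; then 60 °C
Reagents that add atoms: none
Why: The rhodium carbenoid from 10 adds to the most electron-rich alkene of 6, the C9=C10 enol ether (C1–C10 bond, carbenoid (2+1) closure), and the donor–acceptor cis-divinylcyclopropane 11 expands by a [3,3]-sigmatropic Cope shift through the obligatory boat transition state (C6–C7 bond, seven-membered ring closed as C1–C9 breaks). The closest known reaction type is the tandem cyclopropanation/Cope formal (4+3) cycloaddition of vinyldiazoacetates with dienes. C10 is set by the chiral prolinate catalyst, which selects the enol ether face; the R antipode is assigned by analogy with the sense known for simple alkenes, and the S antipode would be used if the sense proves opposite. C6 and C7 follow from the boat geometry: the E siloxy group on the carbenoid terminus and the E substituent on C7 end up cis to each other and cis to the C10 methyl, which the Z enol ether places anti to both vinyl groups. The step needs reaction at the carbenoid carbon and not at its vinylogous terminus (hydrocarbon solvent, substituted terminus), and attack on the enol ether and not on the E-disubstituted C7=C8 alkene, which is intrinsically unreactive toward donor/acceptor carbenoids. Any trans-divinylcyclopropane should equilibrate on warming by reversible C1–C9 heterolysis of the siloxy/ester-substituted ring and so funnel into the Cope pathway.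

Step 8
Reactants: 12 all-cis cyclohepta-1(5),8-diene ethyl ester
Product: 13 C2 allylic alcohol
Conditions: DIBAL (2.5 equiv), CH2Cl2, −78 °C
Reagents that add atoms: none
Why: 1,2-Reduction of the conjugated ester by DIBAL should give the primary allylic alcohol; silyl ethers and the silyl enol ether are inert.

Step 9
Reactants: 13 C2 allylic alcohol
Product: 14 1α,5α-epoxy alcohol
Conditions: Ti(OiPr)4 (20 mol %), D-(−)-diisopropyl tartrate (24 mol %), t-BuOOH, 4 Å MS, CH2Cl2, −20 °C
Reagents that add atoms: tert-butyl hydroperoxide, CC(C)(C)OO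
Why: Katsuki–Sharpless asymmetric epoxidation of the 1-cycloalkenylmethanol; the D-(−)-tartrate complex should deliver oxygen to the α face (reagent control), fixing C1–O as α and placing the C5–O bond α for the inversion in step 10, while the enol ether has no directing hydroxyl and should not react.

Step 10
Reactants: 14 1α,5α-epoxy alcohol; 15 angelic acid
Product: 16 5β-angelate 1α,2-diol
Conditions: Ti(OiPr)4 (1.5 equiv), CH2Cl2, rt
Reagents that add atoms: none
Why: Titanium-mediated opening of a 2,3-epoxy alcohol by a carboxylic acid at the carbon distal to the carbinol (here C5, the only non-quaternary epoxide carbon) is an SN2 process, so the angelate should enter on the open β face with inversion and leave the tertiary C1–OH α.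

Step 11
Reactants: 16 5β-angelate 1α,2-diol
Product: 17 C2 aldehyde
Conditions: SO3·pyridine, DMSO, iPr2NEt, CH2Cl2, 0 °C
Reagents that add atoms: none
Why: Parikh–Doering oxidation of the only oxidisable (primary) hydroxyl; C9 is still masked as its enol ether, so no lactol or over-oxidation can arise, and C1 has no α-hydrogen.

Step 12
Reactants: 17 C2 aldehyde; 18 (E)-1-bromoprop-1-ene
Product: 19 C2 allylic alcohol (both C2 epimers)
Conditions: CrCl2, NiCl2 (cat.), DMSO, rt
Reagents that add atoms: none
Why: Nozaki–Hiyama–Kishi addition is aldehyde-selective (angelate, free tertiary hydroxyl and silyl groups tolerated) and retains the E alkene geometry; the new C2 center is oxidised in step 15.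

Step 13
Reactants: 19 C2 allylic alcohol (both C2 epimers)
Product: 20 C9 ketone
Conditions: TBAF (1.1 equiv), AcOH (1.2 equiv), THF, −20 °C
Reagents that add atoms: none
Why: Buffered fluoride should cleave the silyl enol ether far faster than the alkyl silyl ethers, and protonation at C8 creates no stereocenter.

Step 14
Reactants: 20 C9 ketone
Product: 21 9β-alcohol
Conditions: Me4NBH(OAc)3, MeCN/AcOH (1:1), −20 °C
Reagents that add atoms: none
Why: Evans–Saksena reduction: the tertiary C1–OH (α) exchanges onto boron and delivers hydride intramolecularly through a six-membered transition state to the α face of the β-positioned C9 ketone, which should give the 1,3-anti diol (C9–OH β, trans to C10–Me).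

Step 15
Reactants: 21 9β-alcohol
Product: 22 crotonoyl ketone
Conditions: MnO2, CH2Cl2, rt
Reagents that add atoms: none
Why: Activated MnO2 should oxidise only the allylic C2 carbinol, so both C2 epimers converge on the E-enone while the saturated C9–OH stays.

Step 16
Reactants: 22 crotonoyl ketone
Product: 23 C6,C12-diol (tetraol)
Conditions: HF·pyridine, pyridine, THF, 0 °C → rt
Reagents that add atoms: none
Why: Acidic fluoride desilylation should free C6–OH and C12–OH without base, so the angelate neither migrates nor isomerises.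

Step 17
Reactants: 23 C6,C12-diol (tetraol)
Product: 24 CNP0183494.1
Conditions: TEMPO (cat.), PhI(OAc)2, CH2Cl2, rt
Reagents that add atoms: none
Why: TEMPO/PhI(OAc)2 oxidative lactonisation of the 1,4-diol: the primary C12–OH is oxidised selectively, the aldehyde is trapped by the cis C6–OH as a lactol, and this is oxidised to the cis-fused γ-lactone under neutral conditions that should not epimerise C11.

Compound list
1 | methyl (S)-3-hydroxy-2-methylpropanoate ((S)-Roche ester) | COC(=O)[C@@H](C)CO | starting material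
2 | methyl (S)-3-(tert-butyldimethylsilyloxy)-2-methylpropanoate | COC(=O)[C@@H](C)CO[Si](C)(C)C(C)(C)C | intermediate
3 | (S)-3-(tert-butyldimethylsilyloxy)-2-methylpropanal | O=C[C@@H](C)CO[Si](C)(C)C(C)(C)C | intermediate
4 | diethyl (2-oxobutyl)phosphonate | CCC(=O)CP(=O)(OCC)OCC | starting material
5 | (4E,6R)-7-(tert-butyldimethylsilyloxy)-6-methylhept-4-en-3-one | CCC(=O)/C=C/[C@@H](C)CO[Si](C)(C)C(C)(C)C | intermediate
6 | (2Z,4E,6R)-3,7-bis(tert-butyldimethylsilyloxy)-6-methylhepta-2,4-diene | C/C=C(O[Si](C)(C)C(C)(C)C)/C=C/[C@@H](C)CO[Si](C)(C)C(C)(C)C | intermediate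
7 | ethyl diazoacetate | CCOC(=O)C=[N+]=[N-] | starting material
8 | (tert-butyldimethylsilyloxy)acetaldehyde | O=CCO[Si](C)(C)C(C)(C)C | starting material
9 | ethyl 4-(tert-butyldimethylsilyloxy)-2-diazo-3-hydroxybutanoate (racemic) | CCOC(=O)C(=[N+]=[N-])C(O)CO[Si](C)(C)C(C)(C)C | intermediate
10 | ethyl (E)-4-(tert-butyldimethylsilyloxy)-2-diazobut-3-enoate | CCOC(=O)C(=[N+]=[N-])/C=C/O[Si](C)(C)C(C)(C)C | intermediate
11 | cis-divinylcyclopropane: ethyl 2-(TBSO)-1-[(E)-2-(TBSO)ethenyl]-3-methyl-2-[(1E,3R)-4-(TBSO)-3-methylbut-1-enyl]cyclopropane-1-carboxylate, the two alkenyl groups cis to each other and trans to the ring methyl | CCOC(=O)[C@@]1(/C=C/O[Si](C)(C)C(C)(C)C)[C@@H](C)[C@]1(O[Si](C)(C)C(C)(C)C)/C=C/[C@@H](C)CO[Si](C)(C)C(C)(C)C | intermediate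
12 | all-cis cycloheptadiene ester: C1=C5 and C8=C9 double bonds, CO2Et on C1, 6α-OTBS, 7α-[(R)-1-(TBSO)propan-2-yl], 9-OTBS (enol ether), 10α-Me | CCOC(=O)C1=C[C@H](O[Si](C)(C)C(C)(C)C)[C@H]([C@@H](C)CO[Si](C)(C)C(C)(C)C)C=C(O[Si](C)(C)C(C)(C)C)[C@@H]1C | intermediate
13 | C2 allylic alcohol: as 12 with CH2OH on C1 in place of CO2Et | OCC1=C[C@H](O[Si](C)(C)C(C)(C)C)[C@H]([C@@H](C)CO[Si](C)(C)C(C)(C)C)C=C(O[Si](C)(C)C(C)(C)C)[C@@H]1C | intermediate
14 | 1α,5α-epoxy alcohol: epoxide across C1–C5 on the α face, CH2OH on C1, otherwise as 13 | OC[C@@]12O[C@@H]1[C@H](O[Si](C)(C)C(C)(C)C)[C@H]([C@@H](C)CO[Si](C)(C)C(C)(C)C)C=C(O[Si](C)(C)C(C)(C)C)[C@@H]2C | intermediate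
15 | angelic acid, (Z)-2-methylbut-2-enoic acid | C/C=C(/C)C(=O)O | starting material
16 | 5β-angelate 1α,2-diol: 5β-O-angeloyl, 1α-OH, CH2OH on C1 (β), 6α-OTBS, 7α side chain, C8=C9 enol OTBS, 10α-Me | C/C=C(/C)C(=O)O[C@H]1[C@H](O[Si](C)(C)C(C)(C)C)[C@H]([C@@H](C)CO[Si](C)(C)C(C)(C)C)C=C(O[Si](C)(C)C(C)(C)C)[C@H](C)[C@@]1(O)CO | intermediate
17 | C2 aldehyde: as 16 with CHO on C1 | C/C=C(/C)C(=O)O[C@H]1[C@H](O[Si](C)(C)C(C)(C)C)[C@H]([C@@H](C)CO[Si](C)(C)C(C)(C)C)C=C(O[Si](C)(C)C(C)(C)C)[C@H](C)[C@@]1(O)C=O | intermediate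
18 | (E)-1-bromoprop-1-ene | C/C=C/Br | starting material
19 | C2 allylic alcohol: as 16 with CH(OH)–(E)-CH=CH–CH3 on C1, both C2 epimers | C/C=C(/C)C(=O)O[C@H]1[C@H](O[Si](C)(C)C(C)(C)C)[C@H]([C@@H](C)CO[Si](C)(C)C(C)(C)C)C=C(O[Si](C)(C)C(C)(C)C)[C@H](C)[C@@]1(O)C(O)/C=C/C | intermediate
20 | C9 ketone: as 19 with C8 methylene and C9 carbonyl | C/C=C(/C)C(=O)O[C@H]1[C@H](O[Si](C)(C)C(C)(C)C)[C@H]([C@@H](C)CO[Si](C)(C)C(C)(C)C)CC(=O)[C@H](C)[C@@]1(O)C(O)/C=C/C | intermediate
21 | 9β-alcohol: as 20 with 9β-OH | C/C=C(/C)C(=O)O[C@H]1[C@H](O[Si](C)(C)C(C)(C)C)[C@H]([C@@H](C)CO[Si](C)(C)C(C)(C)C)C[C@@H](O)[C@H](C)[C@@]1(O)C(O)/C=C/C | intermediate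
22 | crotonoyl ketone: as 21 with (E)-but-2-enoyl on C1 | C/C=C(/C)C(=O)O[C@H]1[C@H](O[Si](C)(C)C(C)(C)C)[C@H]([C@@H](C)CO[Si](C)(C)C(C)(C)C)C[C@@H](O)[C@H](C)[C@@]1(O)C(=O)/C=C/C | intermediate
23 | tetraol: 5β-O-angeloyl, 1α-OH, 1β-crotonoyl, 6α-OH, 7α-[(R)-1-hydroxypropan-2-yl], 9β-OH, 10α-Me cycloheptane | C/C=C(/C)C(=O)O[C@H]1[C@H](O)[C@H]([C@@H](C)CO)C[C@@H](O)[C@H](C)[C@@]1(O)C(=O)/C=C/C | intermediate
24 | CNP0183494.1: cis-fused 12,6-γ-lactone of 23 with (11R)-methyl | C/C=C(/C)C(=O)O[C@H]1[C@@H]2OC(=O)[C@H](C)[C@@H]2C[C@@H](O)[C@H](C)[C@@]1(O)C(=O)/C=C/C | target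

Total step count: 17. Longest linear sequence: 15 steps (steps 1–4 and 7–17, from 1 to 24).

Steps most likely to fail

Step 7. The carbenoid may be diverted: attack through its vinylogous (siloxy-bearing) carbon, collapse of the zwitterionic siloxycyclopropane to a five-membered ring, or poor face control at C10 on the trisubstituted enol ether. The fallback builds the divinylcyclopropane stepwise, setting out from 6. Asymmetric cyclopropanation of the enol ether with ethyl diazoacetate 7 (CuOTf, tBu-bis(oxazoline) of the antipode that gives the required C10 configuration) should give the siloxycyclopropane ester F1. Deprotonation at C1 (LDA, THF, −78 °C) and aldol addition to aldehyde 8 gives the β-hydroxy ester F2. Mesylation and elimination (MsCl, Et3N; then DBU) gives 11, which is heated in toluene and comes back to the route at 12.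

Step 9. Oxygen delivery to the α face may fail, because that face carries both allylic substituents (C10–Me and C6–OTBS) and reagent control then opposes substrate control. The fallback uses only substrate-preferred approaches, setting out from 12 and coming back at 16. Copper-catalysed conjugate borylation of the enoate (CuCl, NaOtBu, DPEphos, B2pin2, MeOH, THF) from the open β face, anti to C6–OTBS, gives the 5β-boronate F3, and NaBO3 oxidation gives the 5β-hydroxy ester F4. Fráter–Seebach hydroxylation of its dianion (LDA, 2.2 equiv, −78 °C; then 2-(phenylsulfonyl)-3-phenyloxaziridine) introduces the C1 hydroxyl anti to the C5 alkoxide and gives the 1α,5β-diol ester F5. Yamaguchi esterification of the secondary C5–OH with 15 (2,4,6-trichlorobenzoyl chloride, Et3N; DMAP, toluene) gives the angelate ester F6. NaBH4 in EtOH at 0 °C, which reduces the α-hydroxy ester chemoselectively, gives 16.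

Step 10. Angelic acid may open the epoxide sluggishly, the new angelate may migrate to the neighbouring primary hydroxyl, or it may isomerise to the tiglate under Lewis acid. The fallback separates inversion at C5 from acylation, setting out from 14 and coming back at 17. Opening with benzoic acid and Ti(OiPr)4 gives the 5β-benzoate F7, and DIBAL at −78 °C removes the benzoate (wherever it sits) to give the triol F8. Selective silylation of the primary hydroxyl (TESCl, imidazole, −20 °C) gives the C2 triethylsilyl ether F9. Yamaguchi esterification with 15 gives the 5β-angelate F10. Swern oxidation, which converts a primary triethylsilyl ether directly into the aldehyde, gives 17.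

Further compounds
F1 | step 7 | ethyl 2-(TBSO)-3-methyl-2-[(1E,3R)-4-(TBSO)-3-methylbut-1-enyl]cyclopropane-1-carboxylate (methyl trans to the alkenyl group) | CCOC(=O)C1[C@@H](C)[C@]1(O[Si](C)(C)C(C)(C)C)/C=C/[C@@H](C)CO[Si](C)(C)C(C)(C)C
F2 | step 7 | aldol adduct of F1 at C1 with aldehyde 8 (1-[2-(TBSO)-1-hydroxyethyl] derivative) | CCOC(=O)C1(C(O)CO[Si](C)(C)C(C)(C)C)[C@@H](C)[C@]1(O[Si](C)(C)C(C)(C)C)/C=C/[C@@H](C)CO[Si](C)(C)C(C)(C)C
F3 | step 9 | 5β-pinacolboronate of the C1–C5 saturated ethyl ester (C8=C9 enol ether retained) | CC1(C)OB(OC1(C)C)[C@H]2[C@H](O[Si](C)(C)C(C)(C)C)[C@H]([C@@H](C)CO[Si](C)(C)C(C)(C)C)C=C(O[Si](C)(C)C(C)(C)C)[C@H](C)C2C(=O)OCC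
F4 | step 9 | 5β-hydroxy ethyl ester | O[C@H]1[C@H](O[Si](C)(C)C(C)(C)C)[C@H]([C@@H](C)CO[Si](C)(C)C(C)(C)C)C=C(O[Si](C)(C)C(C)(C)C)[C@H](C)C1C(=O)OCC
F5 | step 9 | 1α,5β-dihydroxy ethyl ester | O[C@H]1[C@H](O[Si](C)(C)C(C)(C)C)[C@H]([C@@H](C)CO[Si](C)(C)C(C)(C)C)C=C(O[Si](C)(C)C(C)(C)C)[C@H](C)[C@@]1(O)C(=O)OCC
F6 | step 9 | 5β-angelate 1α-hydroxy ethyl ester | C/C=C(/C)C(=O)O[C@H]1[C@H](O[Si](C)(C)C(C)(C)C)[C@H]([C@@H](C)CO[Si](C)(C)C(C)(C)C)C=C(O[Si](C)(C)C(C)(C)C)[C@H](C)[C@@]1(O)C(=O)OCC
F7 | step 10 | 5β-benzoate 1α,2-diol | O=C(O[C@H]1[C@H](O[Si](C)(C)C(C)(C)C)[C@H]([C@@H](C)CO[Si](C)(C)C(C)(C)C)C=C(O[Si](C)(C)C(C)(C)C)[C@H](C)[C@@]1(O)CO)c1ccccc1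
F8 | step 10 | 1α,2,5β-triol | O[C@H]1[C@H](O[Si](C)(C)C(C)(C)C)[C@H]([C@@H](C)CO[Si](C)(C)C(C)(C)C)C=C(O[Si](C)(C)C(C)(C)C)[C@H](C)[C@@]1(O)CO
F9 | step 10 | C2 triethylsilyl ether of the 1α,5β-diol | O[C@H]1[C@H](O[Si](C)(C)C(C)(C)C)[C@H]([C@@H](C)CO[Si](C)(C)C(C)(C)C)C=C(O[Si](C)(C)C(C)(C)C)[C@H](C)[C@@]1(O)CO[Si](CC)(CC)CC
F10 | step 10 | 5β-angelate of the C2 triethylsilyl ether | C/C=C(/C)C(=O)O[C@H]1[C@H](O[Si](C)(C)C(C)(C)C)[C@H]([C@@H](C)CO[Si](C)(C)C(C)(C)C)C=C(O[Si](C)(C)C(C)(C)C)[C@H](C)[C@@]1(O)CO[Si](CC)(CC)CC
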